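Everything rests on making ring B last, on C2 of ring C, instead of bringing it in as an arene. Ring B carries C2'-OH para to C5'-OMe, with C4'-O beside C5' and C1' beside C2': the imprint of a Dötz benzannulation. In one operation a chromium methoxycarbene (C5'), its 1-tert-butoxyvinyl group (C4', C3'), one CO ligand (C2') and a terminal alkyne (C1', C6') are joined through three new C–C bonds, closing ring B with its three oxygens already told apart (free OH, OMe, O-tert-butyl). The precursor is a 2-ethynylchromone carrying rings A and C complete, with O3 and O5 as benzyl ethers.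

Key step: step 8

Assumption: tert-butyl vinyl ether is taken to undergo α-lithiation with t-BuLi in the manner established for methyl and ethyl vinyl ether.

Step 1
Reactants: 1 3-hydroxy-4,5-dimethoxybenzaldehyde
Product: 2 3,4-dimethoxy-5-(methoxymethoxy)benzaldehyde
Conditions: MOMCl, iPr2NEt, CH2Cl2, 0 °C → rt
Reagents that add atoms: chloromethyl methyl ether, COCCl
Why: O-alkylation of the phenol by the reactive α-chloro ether (MOM protection) is routine, and the acetal later serves as the ortho-directing group and as the mask of the oxygen that becomes O1.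

Step 2
Reactants: 2 3,4-dimethoxy-5-(methoxymethoxy)benzaldehyde
Product: 4 3,4-dimethoxy-5-(methoxymethoxy)phenol, via aryl formate 3 (not isolated)
Conditions: mCPBA, CH2Cl2, 0 °C → rt; NaHCO3 wash; then Et3N (cat.), MeOH, rt
Reagents that add atoms: 3-chloroperbenzoic acid, OOC(=O)c1cccc(Cl)c1
Why: Baeyer–Villiger (Dakin-type) oxidation, in which the electron-rich aryl group with its para methoxy migrates to oxygen to give the formate, and base-catalysed methanolysis then frees the phenol that becomes O5.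

Step 3
Reactants: 4 3,4-dimethoxy-5-(methoxymethoxy)phenol
Product: 5 1-(benzyloxy)-3,4-dimethoxy-5-(methoxymethoxy)benzene
Conditions: BnBr, K2CO3, DMF, rt
Reagents that add atoms: benzyl bromide, BrCc1ccccc1
Why: Williamson ether synthesis on an unhindered phenoxide, which fixes the differentiation of the two ring A oxygens that flank the future C4a.

Step 4
Reactants: 5 1-(benzyloxy)-3,4-dimethoxy-5-(methoxymethoxy)benzene; 6 2-(benzyloxy)-N-methoxy-N-methylacetamide
Product: 9 2-(benzyloxy)-1-[6-(benzyloxy)-2-hydroxy-3,4-dimethoxyphenyl]ethan-1-one, via aryllithium 7 (not isolated), via MOM-protected ketone 8 (not isolated)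
Conditions: n-BuLi, THF, 0 °C; 6, −78 → 0 °C; then 3 M HCl, MeOH, 50 °C
Reagents that add atoms: none
Why: Directed ortho-metalation removes the only hydrogen ortho to the chelating OMOM group (the C–H between OMOM and OBn), the Weinreb amide acylation stops at the ketone through its chelated tetrahedral adduct, and dilute methanolic acid cleaves the MOM acetal while leaving both benzyl ethers.

Step 5
Reactants: 9 2-(benzyloxy)-1-[6-(benzyloxy)-2-hydroxy-3,4-dimethoxyphenyl]ethan-1-one; 10 ethyl 2,2-diethoxyacetate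
Product: 13 3,5-bis(benzyloxy)-7,8-dimethoxy-4-oxo-4H-chromene-2-carbaldehyde, via diketone acetal 11 (not isolated), via chromone acetal 12 (not isolated)
Conditions: LiN(SiMe3)2, THF, −78 °C; 10, −78 °C → rt; then 3 M HCl, THF, 55 °C
Reagents that add atoms: water, O
Why: Crossed Claisen condensation of the ketone dianion with the ester gives the 1,3-diketone, and aqueous acid then closes ring C by attack of the phenol on the new ketone with dehydration (the classical chromone synthesis from 2-hydroxyaryl 1,3-diketones) and hydrolyses the diethyl acetal to the aldehyde.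

Step 6
Reactants: 13 3,5-bis(benzyloxy)-7,8-dimethoxy-4-oxo-4H-chromene-2-carbaldehyde; 14 dimethyl (1-diazo-2-oxopropyl)phosphonate
Product: 15 3,5-bis(benzyloxy)-2-ethynyl-7,8-dimethoxy-4H-chromen-4-one
Conditions: 14, K2CO3, MeOH–THF, 0 °C → rt
Reagents that add atoms: none
Why: Seyferth–Gilbert homologation in the Ohira–Bestmann variant, in which the diazomethylphosphonate anion released by methanolysis adds to the non-enolisable aldehyde, olefination gives a diazoalkene, and loss of N2 with 1,2-hydrogen shift gives the terminal alkyne.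

Step 7
Reactants: 16 tert-butyl vinyl ether; 17 chromium hexacarbonyl
Product: 20 pentacarbonyl[(1-tert-butoxyvinyl)(methoxy)carbene]chromium, via vinyllithium 18 (not isolated), via lithium acylchromate 19 (not isolated)
Conditions: t-BuLi, THF, −78 → 0 °C; Cr(CO)6, 0 °C → rt; then Me3OBF4, CH2Cl2, 0 °C
Reagents that add atoms: trimethyloxonium tetrafluoroborate, C[O+](C)C.F[B-](F)(F)F
Why: Fischer carbene synthesis, in which the α-lithiated enol ether adds to a CO ligand of Cr(CO)6 and the resulting acylchromate is O-methylated by the Meerwein salt; the α-alkoxy substituent should stabilise the alkenyl complex against polymerisation.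

Step 8
Reactants: 15 3,5-bis(benzyloxy)-2-ethynyl-7,8-dimethoxy-4H-chromen-4-one; 20 pentacarbonyl[(1-tert-butoxyvinyl)(methoxy)carbene]chromium
Product: 22 3,5-bis(benzyloxy)-2-(4-tert-butoxy-2-hydroxy-5-methoxyphenyl)-7,8-dimethoxy-4H-chromen-4-one, via tricarbonylchromium arene complex 21 (not isolated)
Conditions: 20 (1.5 equiv), THF (degassed, 0.05 M), 50 °C; then air, MeCN, rt
Reagents that add atoms: none
Why: Dötz benzannulation, a reaction established for alkenyl(methoxy)carbene complexes of chromium (1-alkoxyalkenyl ones included) with terminal alkynes: thermal loss of one CO from 20, alkyne coordination and insertion into the Cr=C bond, then CO insertion to a chromium-bound dienylketene. Ring B closes as a six-membered carbocycle by 6π electrocyclisation of that ketene, which forms C2'–C3' after C5'–C6' and C1'–C2', and the former vinyl CH2 then gives up a hydrogen so that C2' emerges as a free phenol. No stereocentre is formed. The selectivity required is the orientation of alkyne insertion: the bulky chromonyl substituent should end on the carbon that takes up CO (C1' next to C2') and the CH terminus on the carbene carbon (C6' next to C5'), the steric preference general for terminal alkynes. O1 and the 3-benzyloxy group temper the electron poverty of the alkyne, and aerial demetalation rather than (NH4)2Ce(NO3)6 should free ring B from Cr(CO)3 without oxidising the para-methoxyphenol to a quinone.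

Step 9
Reactants: 22 3,5-bis(benzyloxy)-2-(4-tert-butoxy-2-hydroxy-5-methoxyphenyl)-7,8-dimethoxy-4H-chromen-4-one
Product: 23 3,5-bis(benzyloxy)-2-(2,4-dihydroxy-5-methoxyphenyl)-7,8-dimethoxy-4H-chromen-4-one
Conditions: TFA, CH2Cl2, 0 °C → rt
Reagents that add atoms: none
Why: Acidolysis of the aryl tert-butyl ether (ionisation to the tert-butyl cation, lost as isobutene) proceeds under conditions that leave methyl and benzyl ethers alone, and acid at room temperature, applied while O5 is still benzylated, avoids ring-opening isomerisation of the 5,7,8-oxygenated chromone.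

Step 10
Reactants: 23 3,5-bis(benzyloxy)-2-(2,4-dihydroxy-5-methoxyphenyl)-7,8-dimethoxy-4H-chromen-4-one
Product: 24 2-(2,4-dihydroxy-5-methoxyphenyl)-3,5-dihydroxy-7,8-dimethoxy-4H-chromen-4-one (target)
Conditions: H2 (1 atm), 10% Pd/C, EtOAc–MeOH, rt
Reagents that add atoms: none
Why: Hydrogenolysis of the two benzyl ethers over Pd/C is neutral and should spare the methyl ethers and the tetrasubstituted, vinylogous-ester C2=C3 bond of ring C.

Compound list
1 | 3-hydroxy-4,5-dimethoxybenzaldehyde | COc1cc(C=O)cc(O)c1OC | starting material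
2 | 3,4-dimethoxy-5-(methoxymethoxy)benzaldehyde | COCOc1cc(C=O)cc(OC)c1OC | intermediate
3 | 3,4-dimethoxy-5-(methoxymethoxy)phenyl formate | O=COc1cc(OC)c(OC)c(OCOC)c1 | intermediate
4 | 3,4-dimethoxy-5-(methoxymethoxy)phenol | Oc1cc(OC)c(OC)c(OCOC)c1 | intermediate
5 | 1-(benzyloxy)-3,4-dimethoxy-5-(methoxymethoxy)benzene | COCOc1cc(OCc2ccccc2)cc(OC)c1OC | intermediate
6 | 2-(benzyloxy)-N-methoxy-N-methylacetamide | CON(C)C(=O)COCc1ccccc1 | starting material
7 | [6-(benzyloxy)-3,4-dimethoxy-2-(methoxymethoxy)phenyl]lithium | [Li]c1c(OCOC)c(OC)c(OC)cc1OCc1ccccc1 | intermediate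
8 | 2-(benzyloxy)-1-[6-(benzyloxy)-3,4-dimethoxy-2-(methoxymethoxy)phenyl]ethan-1-one | COCOc1c(OC)c(OC)cc(OCc2ccccc2)c1C(=O)COCc1ccccc1 | intermediate
9 | 2-(benzyloxy)-1-[6-(benzyloxy)-2-hydroxy-3,4-dimethoxyphenyl]ethan-1-one | COc1cc(OCc2ccccc2)c(C(=O)COCc2ccccc2)c(O)c1OC | intermediate
10 | ethyl 2,2-diethoxyacetate | CCOC(=O)C(OCC)OCC | starting material
11 | 2-(benzyloxy)-1-[6-(benzyloxy)-2-hydroxy-3,4-dimethoxyphenyl]-4,4-diethoxybutane-1,3-dione | CCOC(OCC)C(=O)C(OCc1ccccc1)C(=O)c1c(O)c(OC)c(OC)cc1OCc1ccccc1 | intermediate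
12 | 3,5-bis(benzyloxy)-2-(diethoxymethyl)-7,8-dimethoxy-4H-chromen-4-one | CCOC(OCC)c1oc2c(OC)c(OC)cc(OCc3ccccc3)c2c(=O)c1OCc1ccccc1 | intermediate
13 | 3,5-bis(benzyloxy)-7,8-dimethoxy-4-oxo-4H-chromene-2-carbaldehyde | O=Cc1oc2c(OC)c(OC)cc(OCc3ccccc3)c2c(=O)c1OCc1ccccc1 | intermediate
14 | dimethyl (1-diazo-2-oxopropyl)phosphonate | COP(=O)(OC)C(=[N+]=[N-])C(C)=O | starting material
15 | 3,5-bis(benzyloxy)-2-ethynyl-7,8-dimethoxy-4H-chromen-4-one | C#Cc1oc2c(OC)c(OC)cc(OCc3ccccc3)c2c(=O)c1OCc1ccccc1 | intermediate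
16 | tert-butyl vinyl ether | C=COC(C)(C)C | starting material
17 | chromium hexacarbonyl | O=C=[Cr](=C=O)(=C=O)(=C=O)(=C=O)=C=O | starting material
18 | (1-tert-butoxyvinyl)lithium | [Li]C(=C)OC(C)(C)C | intermediate
19 | lithium pentacarbonyl[(1-tert-butoxyvinyl)(oxido)carbene]chromate | [Li+].[O-]C(=[Cr](=C=O)(=C=O)(=C=O)(=C=O)=C=O)C(=C)OC(C)(C)C | intermediate
20 | pentacarbonyl[(1-tert-butoxyvinyl)(methoxy)carbene]chromium | COC(=[Cr](=C=O)(=C=O)(=C=O)(=C=O)=C=O)C(=C)OC(C)(C)C | intermediate
21 | tricarbonylchromium complex of 22, metal η6-bound to ring B (bond to the ring not drawn) | COc1cc(-c2oc3c(OC)c(OC)cc(OCc4ccccc4)c3c(=O)c2OCc2ccccc2)c(O)cc1OC(C)(C)C.O=C=[Cr](=C=O)=C=O | intermediate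
22 | 3,5-bis(benzyloxy)-2-(4-tert-butoxy-2-hydroxy-5-methoxyphenyl)-7,8-dimethoxy-4H-chromen-4-one | COc1cc(-c2oc3c(OC)c(OC)cc(OCc4ccccc4)c3c(=O)c2OCc2ccccc2)c(O)cc1OC(C)(C)C | intermediate
23 | 3,5-bis(benzyloxy)-2-(2,4-dihydroxy-5-methoxyphenyl)-7,8-dimethoxy-4H-chromen-4-one | COc1cc(-c2oc3c(OC)c(OC)cc(OCc4ccccc4)c3c(=O)c2OCc2ccccc2)c(O)cc1O | intermediate
24 | 2-(2,4-dihydroxy-5-methoxyphenyl)-3,5-dihydroxy-7,8-dimethoxy-4H-chromen-4-one (no stereocentres) | COc1cc(-c2oc3c(OC)c(OC)cc(O)c3c(=O)c2O)c(O)cc1O | target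

Total step count: 10. Longest linear sequence: 9 steps (steps 1–6 and 8–10, from 1 to 24); step 7 is a one-step branch.

Steps most likely to fail

Step 8. The electron-poor, conjugated alkyne may insert slowly or twice, the vinylcarbene may divert to cyclobutenone or furan formation instead of electrocyclisation, or the electron-rich para-methoxyphenol may be over-oxidised during demetalation. The fallback gives up the benzannulation and assembles ring C around a ready-made ring B, setting out from ketone 9 and rejoining the route at 24. Purchased 2,4-dihydroxy-5-methoxybenzaldehyde is benzylated twice (BnBr, K2CO3, DMF) to 2,4-bis(benzyloxy)-5-methoxybenzaldehyde F1. Claisen–Schmidt condensation of 9 with it (KOH, EtOH, rt) should give the α-benzyloxy chalcone (Z)-2-(benzyloxy)-1-[6-(benzyloxy)-2-hydroxy-3,4-dimethoxyphenyl]-3-[2,4-bis(benzyloxy)-5-methoxyphenyl]prop-2-en-1-one F2. Iodine-catalysed oxidative cyclisation in DMSO at 120 °C should close ring C to 3,5-bis(benzyloxy)-2-[2,4-bis(benzyloxy)-5-methoxyphenyl]-7,8-dimethoxy-4H-chromen-4-one F3, and hydrogenolysis of all four benzyl ethers (H2, Pd/C) would then give 24.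

Step 6. Methoxide may add to C2 of the chromone aldehyde or to the newly formed activated alkyne, opening ring C or giving enol ethers. The fallback is a Corey–Fuchs sequence in aprotic media, from 13 back to 15. CBr4 and PPh3 in CH2Cl2 at 0 °C should convert 13 into 3,5-bis(benzyloxy)-2-(2,2-dibromovinyl)-7,8-dimethoxy-4H-chromen-4-one F4. Bromine–lithium exchange with n-BuLi in THF at −78 °C, rearrangement of the carbenoid to the lithium acetylide and a cold NH4Cl quench would then give 15.

Step 5. C-acylation of the hindered α-benzyloxy enolate by the moderately electrophilic ester may be sluggish, or the O5 benzyl group may be partly lost in the aqueous acid stage. The fallback uses the more electrophilic, non-enolisable diethyl oxalate and adjusts the oxidation level afterwards, from 9 back to 13. Condensation of 9 with diethyl oxalate (LiN(SiMe3)2, THF) should give ethyl 3-(benzyloxy)-4-[6-(benzyloxy)-2-hydroxy-3,4-dimethoxyphenyl]-2,4-dioxobutanoate F5. Anhydrous acid (p-TsOH, EtOH, 60 °C) should cyclise it to ethyl 3,5-bis(benzyloxy)-7,8-dimethoxy-4-oxo-4H-chromene-2-carboxylate F6. Reduction of the activated ester with NaBH4 (MeOH–THF, 0 °C) should give 3,5-bis(benzyloxy)-2-(hydroxymethyl)-7,8-dimethoxy-4H-chromen-4-one F7, and Dess–Martin periodinane (CH2Cl2, rt) would oxidise it to 13.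

Further compounds
F1 | step 8 | 2,4-bis(benzyloxy)-5-methoxybenzaldehyde | COc1cc(C=O)c(OCc2ccccc2)cc1OCc1ccccc1
F2 | step 8 | (Z)-2-(benzyloxy)-1-[6-(benzyloxy)-2-hydroxy-3,4-dimethoxyphenyl]-3-[2,4-bis(benzyloxy)-5-methoxyphenyl]prop-2-en-1-one | COc1cc(/C=C(\OCc2ccccc2)C(=O)c2c(O)c(OC)c(OC)cc2OCc2ccccc2)c(OCc2ccccc2)cc1OCc1ccccc1
F3 | step 8 | 3,5-bis(benzyloxy)-2-[2,4-bis(benzyloxy)-5-methoxyphenyl]-7,8-dimethoxy-4H-chromen-4-one | COc1cc(-c2oc3c(OC)c(OC)cc(OCc4ccccc4)c3c(=O)c2OCc2ccccc2)c(OCc2ccccc2)cc1OCc1ccccc1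
F4 | step 6 | 3,5-bis(benzyloxy)-2-(2,2-dibromovinyl)-7,8-dimethoxy-4H-chromen-4-one | BrC(Br)=Cc1oc2c(OC)c(OC)cc(OCc3ccccc3)c2c(=O)c1OCc1ccccc1
F5 | step 5 | ethyl 3-(benzyloxy)-4-[6-(benzyloxy)-2-hydroxy-3,4-dimethoxyphenyl]-2,4-dioxobutanoate | CCOC(=O)C(=O)C(OCc1ccccc1)C(=O)c1c(O)c(OC)c(OC)cc1OCc1ccccc1
F6 | step 5 | ethyl 3,5-bis(benzyloxy)-7,8-dimethoxy-4-oxo-4H-chromene-2-carboxylate | CCOC(=O)c1oc2c(OC)c(OC)cc(OCc3ccccc3)c2c(=O)c1OCc1ccccc1
F7 | step 5 | 3,5-bis(benzyloxy)-2-(hydroxymethyl)-7,8-dimethoxy-4H-chromen-4-one | OCc1oc2c(OC)c(OC)cc(OCc3ccccc3)c2c(=O)c1OCc1ccccc1
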